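The constants used here are those of an exercise.

Rank these flasks by D.X at the end, and bracket the numbers by hand before any run.

    D + E → J + X (k1 = 0.19 M⁻¹ s⁻¹)
    E + J → Q + X (k2 = 0.031 M⁻¹ s⁻¹)
    D + X → D.X (k3 = 2.0 M⁻¹ s⁻¹)

the same everywhere: time 80 s

| run | D | E | remark |
|---|---|---|---|
| blue | 20 mM (fed, over 50 s) | 30.0 mM | all else is in the flask from the start; the feed brings no volume worth counting |
| violet | 20 mM | 30.0 mM | everything together at the start |
| teal | 20 mM | 30.0 mM (fed, over 50 s) | all else is in the flask from the start; the feed brings no volume worth counting |
| amber | 20 mM (in portions, 4, over 50 s) | 30.0 mM | first portion at the start, last at 50 s |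

* the flask that comes out highest in amount of D.X, in percent of the D charged; "all alike" if 1.5 percentage points covers them all (blue / violet / teal / amber / all alike)
* amount of D.X at the end, in percent of the D charged, blue
* amount of D.X at the end, in percent of the D charged, violet
* amount of D.X at the end, in percent of the D charged, teal
* amount of D.X at the end, in percent of the D charged, amber

I worked with the ceiling of X, its quasi-steady level, the c_X at which trapping by D keeps pace with making by D and E, which came to 2.85 mM; c_D cancels from it. With E held and the step from J to Q dropped, c_X climbed towards the ceiling on a clock θ, the running sum of the trapping constant times c_D, and D.X reached the ceiling times θ − 1 + exp(−θ).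

For violet, c_D held at its charge gave θ = 3.20 and a top of 31.9% of the D charged. For the bottom I let D fall as if X stood at the ceiling from the start, at 0.0114 s⁻¹, which gave θ = 2.10. E then sank to 80.1% of its charge, paying for half of the D lost, and the bottom was 13.9%.

To tighten, I took E midway, at 90.0%, and let X lag the ceiling by 25.0 s. D then ended near 50.0%, θ near 2.31, and D.X near 18.1%. Blue and amber hold D back by 25.0 s on average, which lowered their top to 18.7%, and the same tightening gave about 10.6%. Teal I did not reckon. I put violet above blue and amber.

The forecast also named violet, with 19.5% for violet, inside my bracket, and 12.9%, 13.2% and 13.3% for blue, teal and amber, because “having both D and E present from the start gives the longest time with X and D together”. The flasks put violet highest, with 19.5%, against 12.9% for blue, 13.2% for teal and 12.8% for amber.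

In violet at 80.0 s, c_X read 2.33 mM, close to the ceiling taken with the E then left, 2.26 mM, and the making step used D at 0.97 of the rate of trapping. In the neighbour flask, violet with 8.0 mM of D, the ceiling with its E left stood at 2.59 mM, but the lag grew to 62.5 s, c_X read 1.76 mM, and D.X ended at 12.5%.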